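The lower pyran ring (ring F: O1, C2, C3, C4, C4a, C8a) is cut at O1–C2 and C3–C4, which reveals a ring D salicylaldehyde (O1, C8a, C4a, C4) and a cinnamaldehyde whose β-carbon (C2) bears pyrogallol ring E. One amine-catalysed oxa-Michael/aldol domino joins them, closes ring F as a 2H-chromene-3-carbaldehyde and sets C2. Its precursor is (E)-3,4,5-tris(benzyloxy)cinnamaldehyde, used with 4-(benzyloxy)salicylaldehyde. Deformylation, dihydroxylation, benzylic oxidation and debenzylation lead to (+)-dihydrorobinetin, which serves twice: its borohydride-derived 3,4-diol is the C4 electrophile that is bonded to ring E C2' of a second molecule, and a last reduction gives the target.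

Key step: step 2

Remark: locants follow flavan numbering in each unit (upper unit: benzo ring A, pyrogallol ring B, pyran ring C; lower unit: benzo ring D, bridging pyrogallol ring E, pyran ring F). Ring E is carried with C2' unsubstituted, because that carbon is bonded later through the innate nucleophilicity of the free pyrogallol ring. The CIP letter at C2 changes along the route with its neighbours, while the aryl group keeps the same position in space.

Step 1
Reactants: 1 3,4,5-tris(benzyloxy)benzaldehyde; 2 (triphenylphosphoranylidene)acetaldehyde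
Product: 3 (E)-3-[3,4,5-tris(benzyloxy)phenyl]prop-2-enal
Conditions: 2 (1.05 equiv), toluene, 80 °C
Reagents that add atoms: none
Why: Wittig olefination with a formyl-stabilised ylide should give the (E)-enal, and the ylide is kept near one equivalent because the product enal is itself a slower Wittig acceptor.

Step 2
Reactants: 3 (E)-3-[3,4,5-tris(benzyloxy)phenyl]prop-2-enal; 4 4-(benzyloxy)-2-hydroxybenzaldehyde
Product: 6 (R)-7-(benzyloxy)-2-[3,4,5-tris(benzyloxy)phenyl]-2H-chromene-3-carbaldehyde, via chromanol aldehyde 5 (not isolated)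
Conditions: (S)-2-[diphenyl(trimethylsilyloxy)methyl]pyrrolidine (20 mol %), 2-nitrobenzoic acid (20 mol %), 4 Å molecular sieves, toluene, rt
Reagents that add atoms: none
Why: The secondary amine condenses with enal 3 to an (E), s-trans iminium ion, the phenol oxygen of 4 adds to its β-carbon (the future C2), and the enamine so formed attacks the neighbouring formyl carbon (C3–C4 bond) before loss of water and hydrolysis release 6 and the catalyst, 5 being the aldol stage in free or catalyst-bound form. The closest known reaction type is the diarylprolinol silyl ether-catalysed oxa-Michael/aldol condensation domino of salicylaldehydes with β-aryl enals, used here on a new pair of partners. Ring F closes in the aldol event as a 6-exo-trig (enolexo) attack of the enamine carbon on the aryl aldehyde. The only new stereocentre, C2, is under catalyst control: the CPh2(OSiMe3) group of the (S)-pyrrolidine covers one face of the planar iminium ion, so that oxygen should add to the open Si face of the β-carbon, which corresponds to (R)-6 and to the lower C2 of the target. The step needs enantiofacial selectivity at C2 and must outrun the reversible oxa-Michael addition; the defined (E)-geometry of 3 fixes one iminium geometry, and the ortho formyl group of 4 traps the enamine within the same molecule and makes the sequence irreversible through dehydration.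

Step 3
Reactants: 6 (R)-7-(benzyloxy)-2-[3,4,5-tris(benzyloxy)phenyl]-2H-chromene-3-carbaldehyde
Product: 7 (S)-7-(benzyloxy)-2-[3,4,5-tris(benzyloxy)phenyl]-2H-chromene
Conditions: RhCl(PPh3)3 (1.1 equiv), toluene, 90–110 °C, argon, dark
Reagents that add atoms: none
Why: Tsuji–Wilkinson decarbonylation (formyl C–H oxidative addition to monovalent rhodium, CO extrusion, C–H reductive elimination) should excise the formyl carbon and leave C3=C4 in place, and the stoichiometric complex allows the lowest workable temperature so that C2 is not scrambled by electrocyclic opening of the 2H-chromene.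

Step 4
Reactants: 7 (S)-7-(benzyloxy)-2-[3,4,5-tris(benzyloxy)phenyl]-2H-chromene
Product: 8 (2R,3S,4S)-7-(benzyloxy)-2-[3,4,5-tris(benzyloxy)phenyl]chromane-3,4-diol (2,3-trans-3,4-cis)
Conditions: OsO4 (2 mol %), N-methylmorpholine N-oxide (1.5 equiv), acetone/H2O, rt
Reagents that add atoms: OsO4 (osmium tetroxide), O=[Os](=O)(=O)=O; N-methylmorpholine N-oxide, C[N+]1([O-])CCOCC1
Why: Upjohn dihydroxylation should add both oxygens to the electron-rich styrene-type C3=C4 bond from the face opposite the C2 aryl group, which sets C3 (S) and C4 (S) cis to each other and trans to the aryl group under substrate control from C2.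

Step 5
Reactants: 8 (2R,3S,4S)-7-(benzyloxy)-2-[3,4,5-tris(benzyloxy)phenyl]chromane-3,4-diol
Product: 9 (2R,3R)-7-(benzyloxy)-3-hydroxy-2-[3,4,5-tris(benzyloxy)phenyl]chroman-4-one
Conditions: activated MnO2 (excess), CH2Cl2, rt
Reagents that add atoms: none
Why: Activated MnO2 is expected to oxidise only the benzylic C4 carbinol, which is activated by the para benzyloxy group and O1, and to leave the non-benzylic C3 carbinol, so that the 2,3-trans relation from step 4 is carried into the dihydroflavonol (chemoselective benzylic alcohol oxidation).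

Step 6
Reactants: 9 (2R,3R)-7-(benzyloxy)-3-hydroxy-2-[3,4,5-tris(benzyloxy)phenyl]chroman-4-one
Product: 10 (2R,3R)-3,7-dihydroxy-2-(3,4,5-trihydroxyphenyl)chroman-4-one, (+)-dihydrorobinetin
Conditions: H2 (1 atm), Pd(OH)2/C, THF/MeOH, rt
Reagents that add atoms: none
Why: Hydrogenolysis should cleave the four benzyl ethers, while the aryl ketone, deactivated as a vinylogous ester by O1 and the C7 oxygen, and the cyclic C2–O1 ether are expected to survive at one atmosphere without acid.

Step 7
Reactants: 10 (+)-dihydrorobinetin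
Product: 11 (2R,3S,4R)-2-(3,4,5-trihydroxyphenyl)chromane-3,4,7-triol, (+)-leucorobinetinidin
Conditions: NaBH4 (excess), EtOH, 0 °C to rt, argon; work-up at pH 5–6; only a minor portion of the batch of 10 is used
Reagents that add atoms: none
Why: Borohydride reduction of the C4 ketone of a 2,3-trans-dihydroflavonol should give the flavan-3,4-diol, mainly with the equatorial C4 hydroxyl trans to the C3 hydroxyl through axial hydride delivery; the C4 configuration is of no consequence here because C4 is ionised in step 8, and the rest of 10 is kept as the nucleophile for that step.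

Step 8
Reactants: 11 (+)-leucorobinetinidin; 10 (+)-dihydrorobinetin
Product: 12 (2R,3R)-2-{2-[(2R,3S,4S)-3,7-dihydroxy-2-(3,4,5-trihydroxyphenyl)chroman-4-yl]-3,4,5-trihydroxyphenyl}-3,7-dihydroxychroman-4-one, robinetinidol-(4α→2')-dihydrorobinetin
Conditions: fourfold excess of the dihydroflavonol, 0.1 M HCl, H2O/EtOH, rt, argon; chromatography on Sephadex LH-20
Reagents that add atoms: none
Why: In this acid-catalysed flavan-3,4-diol/phenol condensation (Friedel–Crafts-type benzylic substitution with loss of water) ionisation of C4–OH of 11 gives a cation stabilised by the para C7 hydroxyl and O1, which should be captured by C2' (equivalent to C6') of the free pyrogallol ring E of 10, the most nucleophilic carbon there because ring D is deactivated by its conjugated C4 carbonyl, with attack anti to the C3 hydroxyl setting the upper C4 as (S) (3,4-trans) and the excess of 10 holding back self-condensation of 11.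

Step 9
Reactants: 12 robinetinidol-(4α→2')-dihydrorobinetin
Product: 13 (2R,3S,4R)-2-{2-[(2R,3S,4S)-3,7-dihydroxy-2-(3,4,5-trihydroxyphenyl)chroman-4-yl]-3,4,5-trihydroxyphenyl}chromane-3,4,7-triol, the target CNP0205451.4
Conditions: NaBH4 (excess), EtOH, 0 °C to rt, argon; work-up at pH 5–6
Reagents that add atoms: none
Why: Borohydride reduction of the ring F ketone should proceed, as in step 7, by axial hydride delivery to give the equatorial C4 hydroxyl trans to the C3 hydroxyl, which sets the lower C4 as (R), and the near-neutral work-up protects the acid-labile flavan-3,4-diol.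

Compound list
1 | 3,4,5-tris(benzyloxy)benzaldehyde | O=Cc1cc(OCc2ccccc2)c(OCc2ccccc2)c(OCc2ccccc2)c1 | starting material
2 | (triphenylphosphoranylidene)acetaldehyde | O=CC=P(c1ccccc1)(c1ccccc1)c1ccccc1 | starting material
3 | (E)-3-[3,4,5-tris(benzyloxy)phenyl]prop-2-enal | O=C/C=C/c1cc(OCc2ccccc2)c(OCc2ccccc2)c(OCc2ccccc2)c1 | intermediate
4 | 4-(benzyloxy)-2-hydroxybenzaldehyde | O=Cc1ccc(OCc2ccccc2)cc1O | starting material
5 | (2S)-7-(benzyloxy)-4-hydroxy-2-[3,4,5-tris(benzyloxy)phenyl]chromane-3-carbaldehyde, C3 and C4 not defined | c1ccccc1COc1cc(cc(OCc2ccccc2)c1OCc1ccccc1)[C@H]1Oc2cc(OCc3ccccc3)ccc2C(O)C1C=O | intermediate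
6 | (R)-7-(benzyloxy)-2-[3,4,5-tris(benzyloxy)phenyl]-2H-chromene-3-carbaldehyde | c1ccccc1COc1cc(cc(OCc2ccccc2)c1OCc1ccccc1)[C@H]1Oc2cc(OCc3ccccc3)ccc2C=C1C=O | intermediate
7 | (S)-7-(benzyloxy)-2-[3,4,5-tris(benzyloxy)phenyl]-2H-chromene | c1ccccc1COc1cc(cc(OCc2ccccc2)c1OCc1ccccc1)[C@H]1Oc2cc(OCc3ccccc3)ccc2C=C1 | intermediate
8 | (2R,3S,4S)-7-(benzyloxy)-2-[3,4,5-tris(benzyloxy)phenyl]chromane-3,4-diol | O[C@H]1c2ccc(OCc3ccccc3)cc2O[C@H](c2cc(OCc3ccccc3)c(OCc3ccccc3)c(OCc3ccccc3)c2)[C@H]1O | intermediate
9 | (2R,3R)-7-(benzyloxy)-3-hydroxy-2-[3,4,5-tris(benzyloxy)phenyl]chroman-4-one | O=C1c2ccc(OCc3ccccc3)cc2O[C@H](c2cc(OCc3ccccc3)c(OCc3ccccc3)c(OCc3ccccc3)c2)[C@H]1O | intermediate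
10 | (2R,3R)-3,7-dihydroxy-2-(3,4,5-trihydroxyphenyl)chroman-4-one, (+)-dihydrorobinetin | O=C1c2ccc(O)cc2O[C@H](c2cc(O)c(O)c(O)c2)[C@H]1O | intermediate
11 | (2R,3S,4R)-2-(3,4,5-trihydroxyphenyl)chromane-3,4,7-triol, (+)-leucorobinetinidin | O[C@@H]1c2ccc(O)cc2O[C@H](c2cc(O)c(O)c(O)c2)[C@H]1O | intermediate
12 | (2R,3R)-2-{2-[(2R,3S,4S)-3,7-dihydroxy-2-(3,4,5-trihydroxyphenyl)chroman-4-yl]-3,4,5-trihydroxyphenyl}-3,7-dihydroxychroman-4-one | Oc1ccc2c(c1)O[C@H](c1cc(O)c(O)c(O)c1)[C@@H](O)[C@@H]2c1c([C@H]2Oc3cc(O)ccc3C(=O)[C@@H]2O)cc(O)c(O)c1O | intermediate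
13 | (2R,3S,4R)-2-{2-[(2R,3S,4S)-3,7-dihydroxy-2-(3,4,5-trihydroxyphenyl)chroman-4-yl]-3,4,5-trihydroxyphenyl}chromane-3,4,7-triol | Oc1ccc2c(c1)O[C@H](c1cc(O)c(O)c(O)c1)[C@@H](O)[C@@H]2c1c([C@H]2Oc3cc(O)ccc3[C@@H](O)[C@@H]2O)cc(O)c(O)c1O | target

Total step count: 9.
Longest linear sequence: 9 steps (1 to 13; compound 10 enters step 8 a second time as the nucleophile).

Steps most likely to fail

Step 8. What may go wrong: the C4 cation from 11 is consumed by further molecules of 11 or by the product (oligomer growth), and attack on the two faces of the cation is not selective enough. Fallback: setting out from 11, the cation is first trapped with benzyl mercaptan (BnSH, AcOH, rt) as (2R,3R)-4-(benzylsulfanyl)-2-(3,4,5-trihydroxyphenyl)chromane-3,7-diol F1, a storable C4 electrophile obtained as its C4 epimers. F1 is then activated by a thiophilic silver salt (AgBF4, THF, 0 °C) in the presence of 10, a known way of forming interflavanyl bonds in an aprotic, nearly neutral medium where the cation is released slowly. The sequence comes back to the route at 12.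

Step 3. What may go wrong: loss of enantiomeric purity at C2 by reversible thermal ring opening of the 2H-chromene, or migration of the double bond, during the hot decarbonylation. Fallback: setting out from 6, the order of events is inverted. Dihydroxylation of the enal double bond (OsO4 cat., N-methylmorpholine N-oxide, citric acid, t-BuOH/H2O, rt) anti to the aryl group should give (2R,3S,4S)-7-(benzyloxy)-3,4-dihydroxy-2-[3,4,5-tris(benzyloxy)phenyl]chromane-3-carbaldehyde F2. This saturated α-hydroxy aldehyde is then decarbonylated with RhCl(PPh3)3 at a lower temperature, with retention at C3, the reaction type known for aldoses. The sequence comes back to the route at 8, and no formyl-free 2H-chromene is heated at any point.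

Step 2. What may go wrong: erosion of enantioselectivity through the reversible oxa-Michael addition, or slow turnover of the electron-rich enal. Fallback: setting out from 1, ring F is built by the chalcone epoxide route instead. Commercial 1-[4-(benzyloxy)-2-hydroxyphenyl]ethan-1-one F3 is protected (MOMCl, i-Pr2NEt, CH2Cl2) as 1-[4-(benzyloxy)-2-(methoxymethoxy)phenyl]ethan-1-one F4. Claisen–Schmidt condensation of F4 with 1 (KOH, EtOH) gives (E)-1-[4-(benzyloxy)-2-(methoxymethoxy)phenyl]-3-[3,4,5-tris(benzyloxy)phenyl]prop-2-en-1-one F5. Juliá–Colonna epoxidation (poly-L-leucine, urea–H2O2, DBU, THF) should give [4-(benzyloxy)-2-(methoxymethoxy)phenyl][(2R,3S)-3-[3,4,5-tris(benzyloxy)phenyl]oxiran-2-yl]methanone F6. HCl in MeOH then removes the methoxymethyl group, and the freed phenol opens the epoxide at the benzylic carbon with inversion. The sequence comes back to the route at 9 and bypasses steps 2 to 5.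

Further compounds
F1 | step 8 | (2R,3R)-4-(benzylsulfanyl)-2-(3,4,5-trihydroxyphenyl)chromane-3,7-diol, C4 epimers | Oc1ccc2c(c1)O[C@H](c1cc(O)c(O)c(O)c1)[C@@H](O)C2SCc1ccccc1
F2 | step 3 | (2R,3S,4S)-7-(benzyloxy)-3,4-dihydroxy-2-[3,4,5-tris(benzyloxy)phenyl]chromane-3-carbaldehyde | O[C@H]1c2ccc(OCc3ccccc3)cc2O[C@H](c2cc(OCc3ccccc3)c(OCc3ccccc3)c(OCc3ccccc3)c2)[C@]1(O)C=O
F3 | step 2 | 1-[4-(benzyloxy)-2-hydroxyphenyl]ethan-1-one | CC(=O)c1ccc(OCc2ccccc2)cc1O
F4 | step 2 | 1-[4-(benzyloxy)-2-(methoxymethoxy)phenyl]ethan-1-one | CC(=O)c1ccc(OCc2ccccc2)cc1OCOC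
F5 | step 2 | (E)-1-[4-(benzyloxy)-2-(methoxymethoxy)phenyl]-3-[3,4,5-tris(benzyloxy)phenyl]prop-2-en-1-one | COCOc1cc(OCc2ccccc2)ccc1C(=O)/C=C/c1cc(OCc2ccccc2)c(OCc2ccccc2)c(OCc2ccccc2)c1
F6 | step 2 | [4-(benzyloxy)-2-(methoxymethoxy)phenyl][(2R,3S)-3-[3,4,5-tris(benzyloxy)phenyl]oxiran-2-yl]methanone | COCOc1cc(OCc2ccccc2)ccc1C(=O)[C@@H]1O[C@H]1c1cc(OCc2ccccc2)c(OCc2ccccc2)c(OCc2ccccc2)c1
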